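Starting material and target together sum to less at the last reading of the gamma run than at its first, and over that small deficit two chemists part.

| flask | starting material | reagent in the second phase | protic impurity | remark | time | volume of the second phase over the first |
|---|---|---|---|---|---|---|
| gamma | 0.075 M | 0.075 M | 0.015 M | run made earlier |  |  |
| flask | 0.050 M | 0.0750 M | 0.0150 M |  | 8.0 h | 1.0 |

gamma run (percent of the starting material charged)

| time / min | target / % | starting material / % |
|---|---|---|
| 4.00 | 0.9 | 99.1 |
| 6.00 | 1.6 | 97.7 |
| 10.0 | 5.3 | 95.6 |
| 20.0 | 9.4 | 89.5 |
| 30.0 | 15.4 | 84.8 |
| 50.0 | 23.8 | 74.4 |

(each reading ± 0.5 percentage points)

- target is meant together with its product in the second phase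
- in the second phase: reagent in the second phase, product in the second phase; everything else is in the first
- charges count per volume of the first phase; a concentration in a rate is the amount of a species over the volume of its own phase; every rate counts per litre of the first phase
- on the list of suspects stand: reagent in the reaction phase <-> reagent in the second phase; starting material + reagent in the reaction phase -> target; target <-> product in the second phase; target -> decomposed product; reagent in the reaction phase + protic impurity -> quenched reagent; reagent in the reaction phase -> decomposed reagent
- the earlier runs hold the two phases in the same ratio of volumes as the flask asked about

* amount of target and product in the second phase together at 8.0 h, in percent of the starting material charged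
* part of the starting material charged that has reacted at 8.0 h

The forecast holds that target, once made, largely stays. It gives 85% reacted (68% to 98%) and 80% target (58% to 92%), “Allowing a few percent for product decomposition”.

I accept its conversion but read a series reaction, starting material to target to decomposed product, with first-order loss of target. In the last two gamma readings the deficits sum to 1.6 percentage points, a rough figure with 0.5 points on each reading. Dividing by the time integrals of target, taken as triangles, gives a loss constant of 0.116 h⁻¹.

The gamma run consumed starting material at about 0.0230 M h⁻¹. As my own estimate, I hold that rate steady for the flask, which puts the use of its charged [starting material] at 2.17 h, and I take its target as born on average at half that time, to age until 8.0 h. The survival, the part of the target made that still stands at the asked time, is 44.8%. My yield is therefore 38.1%.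

The flask gives 51.2% of target with 83.9% reacted.

    reagent in the reaction phase ⇌ reagent in the second phase, rate k1*([reagent in the reaction phase] - [reagent in the second phase]/K1) per volume of the first phase (partition coefficient = 1.23, kL = 1.88 × 10⁻⁴ s⁻¹)
    starting material + reagent in the reaction phase → target (k = 0.0438 L mol⁻¹ s⁻¹)
    target ⇌ product in the second phase, rate k3*([target] - [product in the second phase]/K3) per volume of the first phase (partition coefficient = 0.510, kL = 0.00142 s⁻¹)
    target → decomposed product (k = 3.30 × 10⁻⁵ s⁻¹)
    reagent in the reaction phase + protic impurity → quenched reagent (k = 0.0187 L mol⁻¹ s⁻¹)
    reagent in the reaction phase → decomposed reagent (k = 5.54 × 10⁻⁴ s⁻¹)

That yield lies 29 points below the forecast and 13 points above my figure, so the series view stands nearer. In the flask, target is 61.0% of what reacted, against my survival of 44.8%. The forecast's view has its region early in this flask: at 0.800 h, decomposed product was 1.01% beside 29.9% of target, but by 8.00 h it had reached 32.6%. The neighbour flask with 0.12 M of starting material reacted 50.8%. Its larger charge puts the average birth of target later in my reckoning, so the survival rises to 53.4%, which turns that into 27.1%, and that flask holds 31.3%.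

Readings and results were generated by integration for an exercise, noise included.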